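**Plan**
1. Retrosynthesis: the nine benzyl ethers come off first, then the two gallate esters at O7 and O4'. Ring C is then cut at O1–C8a and C4–C4a together, which leaves ring A as an aryne and an open C2–C3–C4 chain that carries ring B.
2. Enabling feature: in ring A the carbon bearing O1 (C8a) and the carbon bearing C4 (C4a) are neighbours, and C4a stands beside the C5 oxygen. This is the substitution print of a 3-alkoxyaryne, which takes a nucleophile (O1) at the far carbon and leaves the anion next to the oxygen, ready for an electrophile (C4).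
3. Precursors: ring A is an o-silylaryl triflate with O5 as benzyl ether and O7 as allyl ether. The two oxygens are told apart by chelation to a formyl group, which later becomes the triflate oxygen. The chain has O1 masked as a triethylsilyl ether, O3 as benzyl ether and C4 as a primary bromide. All helpers (SiMe3/OTf, SiEt3, Br) leave in the key step.
4. Forward order: rings A and B are bought as 5-bromoresorcinol and 3,4-dihydroxybenzaldehyde. Ring C closes in the aryne annulation, followed by deallylation at O7/O4', double galloylation and global hydrogenolysis.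
5. Stereochemistry: C2 and C3 come from one Sharpless kinetic resolution (erythro epoxy alcohol, D-(−)-DIPT). No later step breaks a bond at either centre, so the anti chain becomes the 2,3-trans (2R,3S) ring.

Key step: step 13

Remark: flavan numbering (O1, C2–C4, C4a, C5–C8, C8a, primed ring B) is used for all intermediates, also before ring C exists; the three starting materials are taken as commercial.

**Fragment 1 (ring A, aryne precursor)**

Step 1
Reactants: 1 5-bromoresorcinol
Product: 2 2-bromo-4,6-dihydroxybenzaldehyde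
Conditions: POCl3, DMF, MeCN, 0 °C to rt; then H2O, 50 °C
Reagents that add atoms: N,N-dimethylformamide CN(C)C=O; water O
Why: Vilsmeier–Haack formylation should strike the position para to one hydroxyl and ortho to the other (as in orcinol), which puts the formyl carbon on the future C4a between bromine (future C8a) and an oxygen (future O5).

Step 2
Reactants: 2 2-bromo-4,6-dihydroxybenzaldehyde
Product: 3 4-(allyloxy)-2-bromo-6-hydroxybenzaldehyde
Conditions: allyl bromide (1 equiv), K2CO3 (1 equiv), acetone, rt to 40 °C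
Reagents that add atoms: allyl bromide C=CCBr
Why: Williamson etherification under limiting mild base should alkylate only the para 4-OH (future O7), because the 6-OH is held in a hydrogen bond to the formyl oxygen.

Step 3
Reactants: 3 4-(allyloxy)-2-bromo-6-hydroxybenzaldehyde
Product: 4 4-(allyloxy)-2-(benzyloxy)-6-bromobenzaldehyde
Conditions: BnBr, K2CO3, DMF, 60 °C
Reagents that add atoms: benzyl bromide BrCc1ccccc1
Why: Williamson etherification with heating in DMF should overcome the chelation of the remaining phenol (future O5); aryl bromide, aldehyde and allyl ether are inert to it.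

Step 4
Reactants: 4 4-(allyloxy)-2-(benzyloxy)-6-bromobenzaldehyde
Product: 6 4-(allyloxy)-2-(benzyloxy)-6-bromophenol, via aryl formate 5 (not isolated)
Conditions: mCPBA, CH2Cl2, 0 °C to rt; then K2CO3 (cat.), MeOH, 0 °C
Reagents that add atoms: 3-chloroperoxybenzoic acid O=C(OO)c1cccc(Cl)c1
Why: In this Baeyer–Villiger oxidation the aryl group, made electron-rich by its ortho and para alkoxy groups, should migrate to oxygen, and mild methanolysis then cleaves the formate; the terminal allyl ether reacts far more slowly with the peracid.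

Step 5
Reactants: 6 4-(allyloxy)-2-(benzyloxy)-6-bromophenol
Product: 9 4-(allyloxy)-2-(benzyloxy)-6-(trimethylsilyl)phenyl trifluoromethanesulfonate, via aryl trimethylsilyl ether 7 (not isolated), via lithium silylphenoxide 8 (not isolated)
Conditions: (Me3Si)2NH, THF, 70 °C, then evaporation; n-BuLi, THF, −78 °C; Tf2O, −78 °C to rt
Reagents that add atoms: hexamethyldisilazane C[Si](C)(C)N[Si](C)(C)C; trifluoromethanesulfonic anhydride O=S(=O)(OS(=O)(=O)C(F)(F)F)C(F)(F)F
Why: O-silylation, bromine–lithium exchange, retro-Brook O-to-C silyl shift and O-triflation form the standard entry from o-bromophenols to o-silylaryl triflates, and benzyloxy-substituted cases are known to tolerate it.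

**Fragment 2 (ring B and the C2–C3–C4 chain)**

Step 6
Reactants: 10 3,4-dihydroxybenzaldehyde
Product: 11 4-(allyloxy)-3-hydroxybenzaldehyde
Conditions: allyl bromide (1 equiv), NaHCO3, DMF, 40 °C
Reagents that add atoms: allyl bromide C=CCBr
Why: This regioselective Williamson etherification should work because only the more acidic 4-OH, para to the formyl group, is deprotonated by hydrogen carbonate.

Step 7
Reactants: 11 4-(allyloxy)-3-hydroxybenzaldehyde
Product: 12 4-(allyloxy)-3-(benzyloxy)benzaldehyde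
Conditions: BnBr, K2CO3, DMF, rt
Reagents that add atoms: benzyl bromide BrCc1ccccc1
Why: Williamson etherification of the one free phenol.

Step 8
Reactants: 12 4-(allyloxy)-3-(benzyloxy)benzaldehyde
Product: 13 rac-1-[4-(allyloxy)-3-(benzyloxy)phenyl]prop-2-en-1-ol
Conditions: CH2=CHMgBr, THF, 0 °C; then aq. NH4Cl
Reagents that add atoms: vinylmagnesium bromide C=C[Mg]Br
Why: Grignard 1,2-addition to the aldehyde; the carbinol centre forms racemic on purpose, since step 9 resolves it.

Step 9
Reactants: 13 rac-1-[4-(allyloxy)-3-(benzyloxy)phenyl]prop-2-en-1-ol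
Product: 14 (R)-[4-(allyloxy)-3-(benzyloxy)phenyl][(S)-oxiran-2-yl]methanol
Conditions: Ti(OiPr)4 (0.15 equiv), D-(−)-DIPT (0.18 equiv), t-BuOOH (0.45 equiv), 4 Å MS, CH2Cl2, −20 °C
Reagents that add atoms: tert-butyl hydroperoxide CC(C)(C)OO
Why: In the Sharpless kinetic resolution with D-(−)-DIPT the (S)-carbinol is the fast-reacting enantiomer (this fixes C2) and is epoxidised on the face set by the tartrate to give the erythro (anti) epoxy alcohol (this fixes C3), while the slow enantiomer stays as the alkene and is separated; the aryl allyl ether has no directing hydroxyl and is left alone.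

Step 10
Reactants: 14 (R)-[4-(allyloxy)-3-(benzyloxy)phenyl][(S)-oxiran-2-yl]methanol
Product: 15 {(R)-[4-(allyloxy)-3-(benzyloxy)phenyl][(S)-oxiran-2-yl]methoxy}triethylsilane
Conditions: Et3SiCl, imidazole, CH2Cl2, 0 °C
Reagents that add atoms: chlorotriethylsilane CC[Si](Cl)(CC)CC
Why: Standard silylation masks O1 in a form that fluoride will later turn into the alkoxide without bringing a proton into the flask.

Step 11
Reactants: 15 {(R)-[4-(allyloxy)-3-(benzyloxy)phenyl][(S)-oxiran-2-yl]methoxy}triethylsilane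
Product: 16 (1R,2R)-1-[4-(allyloxy)-3-(benzyloxy)phenyl]-3-bromo-1-[(triethylsilyl)oxy]propan-2-ol
Conditions: LiBr, AcOH (2 equiv), THF, rt
Reagents that add atoms: lithium bromide [Li+].[Br-]
Why: Buffered SN2 opening of the terminal epoxide by bromide should occur at the CH2 end (C4), so the C3–O bond and its configuration stay untouched (only the descriptor changes, because bromine raises the rank of C4).

Step 12
Reactants: 16 (1R,2R)-1-[4-(allyloxy)-3-(benzyloxy)phenyl]-3-bromo-1-[(triethylsilyl)oxy]propan-2-ol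
Product: 17 {(1R,2R)-1-[4-(allyloxy)-3-(benzyloxy)phenyl]-2-(benzyloxy)-3-bromopropoxy}triethylsilane
Conditions: 2-benzyloxy-1-methylpyridinium triflate, MgO, PhCF3, 85 °C
Reagents that add atoms: 2-benzyloxy-1-methylpyridinium trifluoromethanesulfonate C[n+]1ccccc1OCc1ccccc1.[O-]S(=O)(=O)C(F)(F)F
Why: Neutral thermal benzyl transfer avoids base (which would re-close the epoxide from the bromohydrin) and strong acid (which would ionise the electron-rich benzylic silyl ether).

**Union and end game**

Step 13
Reactants: 9 4-(allyloxy)-2-(benzyloxy)-6-(trimethylsilyl)phenyl trifluoromethanesulfonate; 17 {(1R,2R)-1-[4-(allyloxy)-3-(benzyloxy)phenyl]-2-(benzyloxy)-3-bromopropoxy}triethylsilane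
Product: 21 (2R,3S)-7-(allyloxy)-2-[4-(allyloxy)-3-(benzyloxy)phenyl]-3,5-bis(benzyloxy)chromane, via aryne 18 (not isolated), via potassium alkoxide 19 (not isolated), via arylpotassium 20 (not isolated)
Conditions: KF, 18-crown-6, 4 Å MS, THF, rt to 40 °C; 9 (2 equiv) added slowly
Reagents that add atoms: none
Why: Proposed new method: fluoride strips the C–SiMe3 group of 9 (loss of triflate gives aryne 18) and the O–SiEt3 group of 17 (alkoxide 19), 19 adds through O1 to C8a of 18, and the aryl anion 20 born at C4a between two oxygens displaces the primary bromide at C4, so that O1–C8a and C4–C4a form in one operation. The closest known reaction types are the annulation of arynes with salicylates or o-hydroxychalcones (O-addition, then capture of the aryl anion by a tethered ester or enone) and the Parham cyclialkylation of o-alkoxyaryllithiums onto primary bromides, and what is new is the pairing of an aliphatic alkoxide with an sp3 leaving group. Ring C closes in the 6-exo-tet mode, and the anion has no other electrophilic carbon within reach. No stereocentre is made, since neither the C2–O1 nor the C3–O bond is touched and C4 is a CH2 group, so the anti relation of 17 is carried over as the 2,3-trans (2R,3S) ring. The regiochemistry needed (O at C8a, C at C4a) is secured by the C5 benzyloxy group beside the triple bond, whose inductive pull distorts the aryne so that nucleophiles attack the far carbon and the charge lands next to oxygen, while the remote C7 allyloxy group has only a weak say. The chemoselectivity needed is aryne capture before 4-exo-tet oxetane closure of 19 and ring closure before protonation of 20, which is served by releasing alkoxide and aryne side by side from their silyl masks in dry aprotic THF with a steady excess of 9.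

Step 14
Reactants: 21 (2R,3S)-7-(allyloxy)-2-[4-(allyloxy)-3-(benzyloxy)phenyl]-3,5-bis(benzyloxy)chromane
Product: 22 (2R,3S)-3,5-bis(benzyloxy)-2-[3-(benzyloxy)-4-hydroxyphenyl]chroman-7-ol
Conditions: Pd(PPh3)4 (5 mol %), morpholine, THF, rt
Reagents that add atoms: none
Why: In this Tsuji–Trost-type deallylation zerovalent palladium ionises only the two aryl allyl ethers and morpholine takes up the allyl groups, which frees exactly O7 and O4' under neutral conditions that leave the benzyl ethers and the flavan alone.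

Step 15
Reactants: 22 (2R,3S)-3,5-bis(benzyloxy)-2-[3-(benzyloxy)-4-hydroxyphenyl]chroman-7-ol; 23 3,4,5-tris(benzyloxy)benzoic acid
Product: 24 (2R,3S)-3,5-bis(benzyloxy)-2-{3-(benzyloxy)-4-[3,4,5-tris(benzyloxy)benzoyloxy]phenyl}chroman-7-yl 3,4,5-tris(benzyloxy)benzoate
Conditions: 23 (2.4 equiv), DCC, DMAP (cat.), CH2Cl2, 0 °C to rt
Reagents that add atoms: none
Why: Steglich esterification; the two phenols are the only free hydroxyl groups, so the site of acylation is fixed by the protecting-group pattern.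

Step 16
Reactants: 24 (2R,3S)-3,5-bis(benzyloxy)-2-{3-(benzyloxy)-4-[3,4,5-tris(benzyloxy)benzoyloxy]phenyl}chroman-7-yl 3,4,5-tris(benzyloxy)benzoate
Product: 25 catechin 7,4'-di-O-gallate
Conditions: H2 (1 atm), Pd(OH)2/C, THF/EtOAc, rt
Reagents that add atoms: none
Why: Catalytic hydrogenolysis should cleave all nine benzyl–oxygen bonds under neutral conditions that spare the aryl esters, the C2–O1 bond and both stereocentres, and the aprotic solvent is chosen to hold back galloyl migration from O4' to O3'.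

**Compound list**
1 | 5-bromoresorcinol | Oc1cc(O)cc(Br)c1 | starting material
2 | 2-bromo-4,6-dihydroxybenzaldehyde | O=Cc1c(O)cc(O)cc1Br | intermediate
3 | 4-(allyloxy)-2-bromo-6-hydroxybenzaldehyde | O=Cc1c(O)cc(OCC=C)cc1Br | intermediate
4 | 4-(allyloxy)-2-(benzyloxy)-6-bromobenzaldehyde | O=Cc1c(OCc2ccccc2)cc(OCC=C)cc1Br | intermediate
5 | 4-(allyloxy)-2-(benzyloxy)-6-bromophenyl formate | O=COc1c(OCc2ccccc2)cc(OCC=C)cc1Br | intermediate
6 | 4-(allyloxy)-2-(benzyloxy)-6-bromophenol | Oc1c(OCc2ccccc2)cc(OCC=C)cc1Br | intermediate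
7 | [4-(allyloxy)-2-(benzyloxy)-6-bromophenoxy]trimethylsilane | C[Si](C)(C)Oc1c(OCc2ccccc2)cc(OCC=C)cc1Br | intermediate
8 | lithium 4-(allyloxy)-2-(benzyloxy)-6-(trimethylsilyl)phenoxide | [Li+].[O-]c1c(OCc2ccccc2)cc(OCC=C)cc1[Si](C)(C)C | intermediate
9 | 4-(allyloxy)-2-(benzyloxy)-6-(trimethylsilyl)phenyl trifluoromethanesulfonate | O=S(=O)(Oc1c(OCc2ccccc2)cc(OCC=C)cc1[Si](C)(C)C)C(F)(F)F | intermediate
10 | 3,4-dihydroxybenzaldehyde | O=Cc1ccc(O)c(O)c1 | starting material
11 | 4-(allyloxy)-3-hydroxybenzaldehyde | O=Cc1ccc(OCC=C)c(O)c1 | intermediate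
12 | 4-(allyloxy)-3-(benzyloxy)benzaldehyde | O=Cc1ccc(OCC=C)c(OCc2ccccc2)c1 | intermediate
13 | rac-1-[4-(allyloxy)-3-(benzyloxy)phenyl]prop-2-en-1-ol | OC(C=C)c1ccc(OCC=C)c(OCc2ccccc2)c1 | intermediate
14 | (R)-[4-(allyloxy)-3-(benzyloxy)phenyl][(S)-oxiran-2-yl]methanol | O[C@H](c1ccc(OCC=C)c(OCc2ccccc2)c1)[C@@H]1CO1 | intermediate
15 | {(R)-[4-(allyloxy)-3-(benzyloxy)phenyl][(S)-oxiran-2-yl]methoxy}triethylsilane | CC[Si](CC)(CC)O[C@H](c1ccc(OCC=C)c(OCc2ccccc2)c1)[C@@H]1CO1 | intermediate
16 | (1R,2R)-1-[4-(allyloxy)-3-(benzyloxy)phenyl]-3-bromo-1-[(triethylsilyl)oxy]propan-2-ol | CC[Si](CC)(CC)O[C@H](c1ccc(OCC=C)c(OCc2ccccc2)c1)[C@@H](O)CBr | intermediate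
17 | {(1R,2R)-1-[4-(allyloxy)-3-(benzyloxy)phenyl]-2-(benzyloxy)-3-bromopropoxy}triethylsilane | CC[Si](CC)(CC)O[C@H](c1ccc(OCC=C)c(OCc2ccccc2)c1)[C@@H](OCc1ccccc1)CBr | intermediate
18 | 5-(allyloxy)-3-(benzyloxy)-1,2-didehydrobenzene (aryne C4a≡C8a) | C=CCOC1=CC#CC(OCc2ccccc2)=C1 | intermediate
19 | potassium (1R,2R)-1-[4-(allyloxy)-3-(benzyloxy)phenyl]-2-(benzyloxy)-3-bromopropan-1-olate | [K+].[O-][C@H](c1ccc(OCC=C)c(OCc2ccccc2)c1)[C@@H](OCc1ccccc1)CBr | intermediate
20 | potassium 4-(allyloxy)-2-(benzyloxy)-6-{(1R,2R)-1-[4-(allyloxy)-3-(benzyloxy)phenyl]-2-(benzyloxy)-3-bromopropoxy}phenide | [K+].C=CCOc1cc(OCc2ccccc2)[c-]c(c1)O[C@H](c1ccc(OCC=C)c(OCc2ccccc2)c1)[C@@H](OCc1ccccc1)CBr | intermediate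
21 | (2R,3S)-7-(allyloxy)-2-[4-(allyloxy)-3-(benzyloxy)phenyl]-3,5-bis(benzyloxy)chromane | C=CCOc1cc(OCc2ccccc2)c2c(c1)O[C@H](c1ccc(OCC=C)c(OCc3ccccc3)c1)[C@@H](OCc1ccccc1)C2 | intermediate
22 | (2R,3S)-3,5-bis(benzyloxy)-2-[3-(benzyloxy)-4-hydroxyphenyl]chroman-7-ol | Oc1cc(OCc2ccccc2)c2c(c1)O[C@H](c1ccc(O)c(OCc3ccccc3)c1)[C@@H](OCc1ccccc1)C2 | intermediate
23 | 3,4,5-tris(benzyloxy)benzoic acid | O=C(O)c1cc(OCc2ccccc2)c(OCc2ccccc2)c(OCc2ccccc2)c1 | starting material
24 | (2R,3S)-3,5-bis(benzyloxy)-2-{3-(benzyloxy)-4-[3,4,5-tris(benzyloxy)benzoyloxy]phenyl}chroman-7-yl 3,4,5-tris(benzyloxy)benzoate | O=C(Oc1cc(OCc2ccccc2)c2c(c1)O[C@H](c1ccc(OC(=O)c3cc(OCc4ccccc4)c(OCc4ccccc4)c(OCc4ccccc4)c3)c(OCc3ccccc3)c1)[C@@H](OCc1ccccc1)C2)c1cc(OCc2ccccc2)c(OCc2ccccc2)c(OCc2ccccc2)c1 | intermediate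
25 | catechin 7,4'-di-O-gallate, (2R,3S) | O=C(Oc1cc(O)c2c(c1)O[C@H](c1ccc(OC(=O)c3cc(O)c(O)c(O)c3)c(O)c1)[C@@H](O)C2)c1cc(O)c(O)c(O)c1 | target

**Count**
Total steps: 16. Longest linear sequence: 11 (steps 6 to 16, from 10 to 25).

**Steps most likely to fail**

1. Step 13.
- What may go wrong: the free alkoxide may close the oxetane (4-exo-tet) or lose HBr before it meets the aryne. The aryl anion may also be protonated or silylated before it reaches C4.
- Fallback by known reactions: it sets out from 9 and 15 and comes back at 21.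
- The aryne from 9 is trapped with iodine (CsF, I2, MeCN; insertion into the I–I bond) to give 5-(allyloxy)-1-(benzyloxy)-2,3-diiodobenzene F1.
- iPrMgCl·LiCl (THF, −40 °C) exchanges the iodine beside the benzyloxy group to give the arylmagnesium chloride F2. Under CuI catalysis this opens epoxide 15 at its CH2 end and forms C4–C4a in the iodoaryl propan-2-ol F3.
- The C3 hydroxyl is benzylated with the pyridinium reagent of step 12 to give the benzyl ether F4. Bu4NF buffered with AcOH then frees the C2 hydroxyl in the iodoaryl propan-1-ol F5.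
- An intramolecular Ullmann etherification (CuI, 1,10-phenanthroline, Cs2CO3, toluene, 110 °C) closes O1–C8a with retention at C2 and gives 21.

2. Step 12.
- What may go wrong: benzyl transfer to the crowded secondary alcohol may be sluggish, and on long heating the silyl group may be lost or migrate, or the bromohydrin may re-close to the epoxide.
- Fallback: the benzylation is postponed until after ring closure. It sets out from 16 and comes back at 21.
- O3 is capped with 2-methoxypropene and catalytic PPTS (CH2Cl2, 0 °C) as the 2-methoxyprop-2-yl acetal F6.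
- F6 is taken with 9 through the conditions of step 13, by way of the potassium alkoxide F7 and the arylpotassium F8, to the 3-O-(2-methoxyprop-2-yl)flavan F9.
- PPTS in MeOH frees the flavan-3-ol F10. This compound holds neither a leaving group nor a silyl ether, so an ordinary Williamson benzylation (NaH, BnBr, DMF, 0 °C) gives 21.

3. Step 16.
- What may go wrong: the galloyl group may migrate from O4' to the freshly freed O3', debenzylation may stall at partly protected stages, or ring C may open by hydrogenolysis at the benzylic C2–O1 bond.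
- Fallback: it sets out from 24 and comes back at 25. Hydrogen and metal are replaced by Lewis-acid debenzylation with a cation scavenger (BCl3, pentamethylbenzene, CH2Cl2, −78 °C, quench with MeOH/CHCl3). This is aprotic and cold, so acyl migration should be slow, and it makes no new intermediate.

**Further compounds**
F1 | step 13 | 5-(allyloxy)-1-(benzyloxy)-2,3-diiodobenzene | C=CCOc1cc(I)c(I)c(OCc2ccccc2)c1
F2 | step 13 | [4-(allyloxy)-2-(benzyloxy)-6-iodophenyl]magnesium chloride | C=CCOc1cc(I)c([Mg]Cl)c(OCc2ccccc2)c1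
F3 | step 13 | (1R,2S)-3-[4-(allyloxy)-2-(benzyloxy)-6-iodophenyl]-1-[4-(allyloxy)-3-(benzyloxy)phenyl]-1-[(triethylsilyl)oxy]propan-2-ol | CC[Si](CC)(CC)O[C@H](c1ccc(OCC=C)c(OCc2ccccc2)c1)[C@@H](O)Cc1c(I)cc(OCC=C)cc1OCc1ccccc1
F4 | step 13 | {(1R,2S)-3-[4-(allyloxy)-2-(benzyloxy)-6-iodophenyl]-1-[4-(allyloxy)-3-(benzyloxy)phenyl]-2-(benzyloxy)propoxy}triethylsilane | CC[Si](CC)(CC)O[C@H](c1ccc(OCC=C)c(OCc2ccccc2)c1)[C@@H](OCc1ccccc1)Cc1c(I)cc(OCC=C)cc1OCc1ccccc1
F5 | step 13 | (1R,2S)-3-[4-(allyloxy)-2-(benzyloxy)-6-iodophenyl]-1-[4-(allyloxy)-3-(benzyloxy)phenyl]-2-(benzyloxy)propan-1-ol | O[C@H](c1ccc(OCC=C)c(OCc2ccccc2)c1)[C@@H](OCc1ccccc1)Cc1c(I)cc(OCC=C)cc1OCc1ccccc1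
F6 | step 12 | {(1R,2R)-1-[4-(allyloxy)-3-(benzyloxy)phenyl]-3-bromo-2-[(2-methoxypropan-2-yl)oxy]propoxy}triethylsilane | CC[Si](CC)(CC)O[C@H](c1ccc(OCC=C)c(OCc2ccccc2)c1)[C@@H](OC(C)(C)OC)CBr
F7 | step 12 | potassium (1R,2R)-1-[4-(allyloxy)-3-(benzyloxy)phenyl]-3-bromo-2-[(2-methoxypropan-2-yl)oxy]propan-1-olate | [K+].[O-][C@H](c1ccc(OCC=C)c(OCc2ccccc2)c1)[C@@H](OC(C)(C)OC)CBr
F8 | step 12 | potassium 4-(allyloxy)-2-(benzyloxy)-6-{(1R,2R)-1-[4-(allyloxy)-3-(benzyloxy)phenyl]-3-bromo-2-[(2-methoxypropan-2-yl)oxy]propoxy}phenide | [K+].C=CCOc1cc(OCc2ccccc2)[c-]c(c1)O[C@H](c1ccc(OCC=C)c(OCc2ccccc2)c1)[C@@H](OC(C)(C)OC)CBr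
F9 | step 12 | (2R,3S)-7-(allyloxy)-2-[4-(allyloxy)-3-(benzyloxy)phenyl]-5-(benzyloxy)-3-[(2-methoxypropan-2-yl)oxy]chromane | C=CCOc1cc(OCc2ccccc2)c2c(c1)O[C@H](c1ccc(OCC=C)c(OCc3ccccc3)c1)[C@@H](OC(C)(C)OC)C2
F10 | step 12 | (2R,3S)-7-(allyloxy)-2-[4-(allyloxy)-3-(benzyloxy)phenyl]-5-(benzyloxy)chroman-3-ol | C=CCOc1cc(OCc2ccccc2)c2c(c1)O[C@H](c1ccc(OCC=C)c(OCc3ccccc3)c1)[C@@H](O)C2
F0 | step 16 | none | none
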